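The coupling partner was charged in excess of the two substrates together, by x = 0.250 of their charge. So the substrates were the limiting reagent, and if T is the fraction of them left, the partner stood at T + x in the same measure.

all flasks: left-handed substrate 0.010 M; right-handed substrate 0.010 M; precatalyst 40 µM

| flask | coupling partner | remark | time |
|---|---|---|---|
| midnight | 0.025 M | the very flask that is asked about, followed so far |  |
| flask | 0.0250 M |  | 80 min |

- midnight (time / min: left-handed substrate / %, right-handed substrate / %, left-handed product / %): 2.00: 43.5, 46.0, 6.7; 6.00: 25.3, 31.9, 28.0; 12.0: 15.2, 18.5, 41.8; 15.0: 11.1, 12.8, 44.8; 25.0: 9.4, 8.8, 50.6; 30.0: 6.7, 5.0, 52.6; 40.0: 7.0, 4.8, 54.8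

(scatter of a reading: 1 percentage point)

1. part of the left-handed substrate and right-handed substrate charged together that has reacted at 80 min
2. excess of left-handed product over right-handed product in the product at 80 min
3. excess of right-handed substrate over left-handed substrate among what is left of the two at 80 min

- free catalyst is single-handed; left-handed substrate and right-handed substrate are mirror images of each other, charged as a racemate, each of them at the stated concentration
- the earlier runs were read with a standard deviation of 1 percentage point
- what may be going on: coupling partner + free catalyst + left-handed substrate -> free catalyst + left-handed product; coupling partner + free catalyst + right-handed substrate -> free catalyst + right-handed product; left-handed substrate <-> right-handed substrate; free catalyst -> spent catalyst; coupling partner + precatalyst -> free catalyst + spent reagent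
- an excess is the difference of the two amounts in percent of their sum
- an excess is below zero if the other one leads

I gave both substrates one mean rate, first order in T, in partner and in free catalyst, and took out the partner's decline by integrating:

−dT/dt = (dD/dt)·T·(T + x), so D = (1/x)·ln[(T + x)/((1 + x)·T)]

D sums the working catalyst over time, in units of the mean rate constant.

I followed this flask in three stages, taking T from its readings, each with their scatter. Early on, T = 57.2% at 6.00 min gave D = 0.558. In the middle, T = 23.9% at 15.0 min gave D = 1.97, a gain of 0.157 min⁻¹. Then T = 11.8% at 40.0 min gave D = 3.66, a slower gain of 0.0674 min⁻¹. With the partner already taken out, I read this slowing as a decay of the catalyst at 0.0497 min⁻¹.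

For the end, I carried that decay on from 40.0 min to 80 min:

D = 3.66 + 0.629 = 4.29

This is the catalyst dose, the working catalyst summed up to the asked time.

T = x/((1 + x)·e^(xD) − 1) = 9.44%, so c = 90.6%

The forecast gave c = 93% (89.5% to 96.5%), eP = 24% and eS = 1%, and of the slowing it said: “The rest is catalyst dying”. My c stood below its c, and I made no reckoning of the two excesses.

The flask gave c = 91.2%, eP = 20.9% and eS = 0.444%, each within the forecast's tolerance.

    coupling partner + free catalyst + left-handed substrate → free catalyst + left-handed product (k = 10000 M⁻² s⁻¹)
    coupling partner + free catalyst + right-handed substrate → free catalyst + right-handed product (k = 5600 M⁻² s⁻¹)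
    left-handed substrate ⇌ right-handed substrate (k = 0.00170 s⁻¹)
    free catalyst → spent catalyst (k = 0.00130 s⁻¹)
    coupling partner + precatalyst → free catalyst + spent reagent (k = 0.0880 M⁻¹ s⁻¹)

Put into the same line, this flask's c means a dose of 4.49, above my 4.29. The neighbouring flask was charged with 1.0 × 10⁻⁵ M of precatalyst, a quarter of this flask's, with the other charges and the time held. Scaling the dose with that charge gave 1.12, and the line returned T = 38.2%, so c = 61.8%. The neighbouring flask gave c = 63.1%.

The data are calculated from invented constants, and the scatter is random.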